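**Retrosynthetic overview**

1. Target 9 ⇐ ester reduction of triphenol ester 8 ⇐ O‑demethylation of phenol ester 7.
2. Feature used: ring A is a pentasubstituted benzene, C1 (bears C8H2OH), C2 (H), C3 (Br), C4 (OH), C5 (OH), C6 (bears benzylic C7). O5 sits next to the benzyl‑bearing C6 and the C8‑bearing C1 sits next to C2–H, which is the pattern a 3‑alkoxyfuran/ynoate cycloaddition leaves after the oxygen bridge opens.
3. Key disconnection: C5–C6 and C1–C2 of ring A ⇒ 3‑bromo‑4‑methoxyfuran 2 (supplies C2, C3, C4, C5, Br, O4, O5) + ynoate 5 (supplies C1, C6, C7, C8 and ring B).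
4. 2 ⇐ 3,4‑dibromofuran 1 (copper‑mediated mono‑methoxylation); 5 ⇐ methyl propiolate 3 + 3‑bromo‑4‑methoxybenzyl bromide 4 (copper‑catalysed sp–sp3 coupling).
5. Ring order: ring B is bought intact; ring A is the only ring formed (step 3).

Key step: step 3

Remark: the target has no stereocentre and is achiral, so the "single enantiomer" condition is met without stereocontrol; 1, 3 and 4 are taken as catalogue compounds.

**Route**

Step 1
Reactants: 1 3,4‑dibromofuran
Product: 2 3‑bromo‑4‑methoxyfuran
Conditions: NaOMe (1.3 equiv), CuBr (20 mol%), MeOH–NMP, 95 °C, sealed tube, stopped before full conversion; distillation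
Reagents that add atoms: sodium methoxide, [Na+].[O-]C
Why: Ullmann‑type copper(I)‑mediated C–O coupling, known for 3‑bromofurans and for mono‑methoxylation of 3,4‑dibromothiophene, should replace one bromine, and the first methoxy group makes the ring more electron‑rich and slows the second substitution, so the mono‑ether should be separable from 1 and the diether.

Step 2
Reactants: 3 methyl propiolate, 4 3‑bromo‑4‑methoxybenzyl bromide
Product: 5 methyl 4‑(3‑bromo‑4‑methoxyphenyl)but‑2‑ynoate
Conditions: CuI (20 mol%), NaI (20 mol%), K2CO3 (1.3 equiv), MeCN, rt, argon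
Reagents that add atoms: none
Why: Copper‑catalysed sp–sp3 coupling of the copper acetylide of the propiolate with the benzylic halide (iodide formed in situ by Finkelstein exchange) should give the skipped ynoate; the aryl bromide is inert to Cu(I) at room temperature and the weak heterogeneous base should limit propargyl–allenyl isomerisation.

Step 3
Reactants: 2 3‑bromo‑4‑methoxyfuran, 5 methyl 4‑(3‑bromo‑4‑methoxyphenyl)but‑2‑ynoate
Product: 7 methyl 5‑bromo‑2‑(3‑bromo‑4‑methoxybenzyl)‑3‑hydroxy‑4‑methoxybenzoate, via 7‑oxanorbornadiene cycloadduct 6 (not isolated)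
Conditions: 2 (3 equiv), PhMe (2 M), BHT (cat.), 90 °C, sealed tube; then TFA (20 mol%), CH2Cl2, 0 °C → rt
Reagents that add atoms: none
Why: A normal‑electron‑demand Diels–Alder reaction should join the furan diene to the ynoate in a concerted suprafacial [4+2] closure of the six‑membered carbocycle (ring A, first as the 7‑oxanorbornadiene 6); the closest known reaction type is the cycloaddition of 3‑alkoxyfurans with acetylenic esters followed by oxa‑bridge opening to 3‑hydroxy‑4‑alkoxybenzoates. The furan α‑carbon next to the methoxy‑bearing carbon has the largest HOMO coefficient (donation from both the ring oxygen and the methoxy group) and should bond to the ynoate β‑carbon, which has the largest LUMO coefficient and carries the benzyl group, so this bridgehead becomes C5 next to C6 and the other new bond is C1–C2. Catalytic acid should then ionise the bridge C–O bond at the C2 bridgehead, because the resulting allyl cation is a vinylogous oxocarbenium ion stabilised by the C4 methoxy group, and loss of the C5 proton aromatises the ring with the former furan oxygen left as O5–H. The two bridgehead stereocentres of 6 form as a racemate and are erased on aromatisation, so no stereocontrol is needed. The selectivity required is regiochemical (C5–C6 rather than C5–C1 bonding, and opening toward the C5 phenol), and both are set by the methoxy group of 2 acting against the single ester acceptor of 5. The furyl and aryl C–Br bonds, the aryl methyl ether and the ester should be inert to heat and catalytic TFA.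

Step 4
Reactants: 7 methyl 5‑bromo‑2‑(3‑bromo‑4‑methoxybenzyl)‑3‑hydroxy‑4‑methoxybenzoate
Product: 8 methyl 5‑bromo‑2‑(3‑bromo‑4‑hydroxybenzyl)‑3,4‑dihydroxybenzoate
Conditions: BBr3 (5 equiv), CH2Cl2, −78 °C → rt; ice–water quench
Reagents that add atoms: none
Why: Lewis‑acid ether cleavage (BBr3 coordinates each aryl methyl ether oxygen and bromide removes the methyl group by SN2) should unmask both phenols while the methyl ester, the aryl bromides and the diarylmethane link survive; doing this before the reduction avoids converting a benzylic alcohol into a benzylic bromide.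

Step 5
Reactants: 8 methyl 5‑bromo‑2‑(3‑bromo‑4‑hydroxybenzyl)‑3,4‑dihydroxybenzoate
Product: 9 [5‑bromo‑2‑(3‑bromo‑4‑hydroxybenzyl)‑3,4‑dihydroxyphenyl]methanol
Conditions: DIBAL‑H (7 equiv), THF, −78 → 0 °C; degassed aq. Rochelle salt, then citric acid to pH 5–6
Reagents that add atoms: none
Why: After the three phenols are converted into aluminium phenoxides, excess DIBAL‑H should reduce the methyl ester to the primary alcohol (hydride reduction of an ester) without touching the aryl bromides, and a near‑neutral tartrate work‑up should keep the 4‑hydroxybenzyl alcohol from ionising to a quinone methide.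

**Compound list**

1 | 3,4‑dibromofuran | Brc1cocc1Br | starting material
2 | 3‑bromo‑4‑methoxyfuran | COc1cocc1Br | intermediate
3 | methyl propiolate | COC(=O)C#C | starting material
4 | 3‑bromo‑4‑methoxybenzyl bromide | COc1ccc(CBr)cc1Br | starting material
5 | methyl 4‑(3‑bromo‑4‑methoxyphenyl)but‑2‑ynoate | COC(=O)C#CCc1ccc(OC)c(Br)c1 | intermediate
6 | methyl 6‑bromo‑3‑(3‑bromo‑4‑methoxybenzyl)‑5‑methoxy‑7‑oxabicyclo[2.2.1]hepta‑2,5‑diene‑2‑carboxylate (racemate; the two bridgehead centres are tied together by the oxygen bridge; not isolated) | COC(=O)C1=C(Cc2ccc(OC)c(Br)c2)C2OC1C(Br)=C2OC | intermediate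
7 | methyl 5‑bromo‑2‑(3‑bromo‑4‑methoxybenzyl)‑3‑hydroxy‑4‑methoxybenzoate | COC(=O)c1cc(Br)c(OC)c(O)c1Cc1ccc(OC)c(Br)c1 | intermediate
8 | methyl 5‑bromo‑2‑(3‑bromo‑4‑hydroxybenzyl)‑3,4‑dihydroxybenzoate | COC(=O)c1cc(Br)c(O)c(O)c1Cc1ccc(O)c(Br)c1 | intermediate
9 | [5‑bromo‑2‑(3‑bromo‑4‑hydroxybenzyl)‑3,4‑dihydroxyphenyl]methanol | OCc1cc(Br)c(O)c(O)c1Cc1ccc(O)c(Br)c1 | target

**Step count**

Total steps: 5. Longest linear sequence: 4 steps (1 → 2 → 7 → 8 → 9, or 4 → 5 → 7 → 8 → 9).

**Steps most likely to fail**

1. Step 3 (key step). A β‑substituted, singly activated alkyne is a weak dienophile, so cycloreversion, thermal decay of the diene or isomerisation of the ynoate to its allenoate may outrun productive addition. Partial loss of regiocontrol, or hydrolysis of the enol ether of the cycloadduct by adventitious water instead of bridge opening, would also cost material.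
Fallback (sets out from 4, comes back at 7): ring A is taken from the arene pool and the C6–C7 bond is made by cross‑coupling. 3‑Bromo‑5‑hydroxy‑4‑methoxybenzoic acid (assumed to be a catalogue compound) is esterified (MeOH, H2SO4, reflux) to methyl 3‑bromo‑5‑hydroxy‑4‑methoxybenzoate F1. F1 should be iodinated at the position between the hydroxyl and the ester (NIS, cat. TsOH, MeCN, 0 °C), as isovanillin‑type phenols halogenate there and the para site is crowded between Br and CO2Me, giving methyl 5‑bromo‑3‑hydroxy‑2‑iodo‑4‑methoxybenzoate F2. Zinc insertion into the benzylic C–Br bond of 4 (Zn dust, LiCl, THF, 0 °C → rt, aryl bromide untouched) gives (3‑bromo‑4‑methoxybenzyl)zinc bromide F3. Negishi coupling of F2 with F3 (2.2 equiv, the first equivalent being consumed by the phenol; Pd(PPh3)4, THF, rt → 40 °C; oxidative addition at C–I preferred over C–Br) should deliver 7.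

2. Step 1. Over‑reaction to the diether, copper‑mediated hydrodebromination, and evaporative or acid‑induced loss of the volatile, enol‑ether‑like product may erode the supply of diene.
Fallback (sets out from 1, comes back at 2): mono bromine–lithium exchange (n‑BuLi 1.0 equiv, Et2O, −78 °C) fixes mono‑functionalisation and gives 3‑bromo‑4‑lithiofuran F4. F4 is trapped with B(OiPr)3 and converted with aqueous KHF2 into potassium (4‑bromofuran‑3‑yl)trifluoroborate F5. Chan–Lam‑type oxidative etherification with methanol (Cu(OAc)2·H2O cat., DMAP, 4 Å MS, CH2Cl2–MeOH, O2, rt) should then give 2.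

3. Step 2. Carbonate‑induced isomerisation of the skipped ynoate to the conjugated allenoate, oxidative homocoupling or conjugate addition of the propiolate, and slow alkylation of the copper acetylide may lower the yield or purity of 5.
Fallback (sets out from 4, comes back at 5): copper‑catalysed coupling of 4 with ethynylmagnesium bromide (CuBr·SMe2 cat., THF, 0 → 50 °C) gives 2‑bromo‑1‑methoxy‑4‑(prop‑2‑yn‑1‑yl)benzene F6. Deprotonation with EtMgBr (THF, 0 °C → rt, no halogen–metal exchange at the aryl bromide) gives [3‑(3‑bromo‑4‑methoxyphenyl)prop‑1‑yn‑1‑yl]magnesium bromide F7. Acylation of F7 with methyl chloroformate (−40 → 0 °C), with no free base present, should give 5.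

**Further compounds**

F1 | step 3 | methyl 3‑bromo‑5‑hydroxy‑4‑methoxybenzoate | COC(=O)c1cc(O)c(OC)c(Br)c1
F2 | step 3 | methyl 5‑bromo‑3‑hydroxy‑2‑iodo‑4‑methoxybenzoate | COC(=O)c1cc(Br)c(OC)c(O)c1I
F3 | step 3 | (3‑bromo‑4‑methoxybenzyl)zinc bromide | COc1ccc(C[Zn]Br)cc1Br
F4 | step 1 | 3‑bromo‑4‑lithiofuran | [Li]c1cocc1Br
F5 | step 1 | potassium (4‑bromofuran‑3‑yl)trifluoroborate | [K+].F[B-](F)(F)c1cocc1Br
F6 | step 2 | 2‑bromo‑1‑methoxy‑4‑(prop‑2‑yn‑1‑yl)benzene | COc1ccc(CC#C)cc1Br
F7 | step 2 | [3‑(3‑bromo‑4‑methoxyphenyl)prop‑1‑yn‑1‑yl]magnesium bromide | COc1ccc(CC#C[Mg]Br)cc1Br
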